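(Its constants were set for the occasion; what happens was integrated by code.)

Take the amounts first: the substrate is charged to the first phase, and the reagent meant for it is charged to the second phase and must cross over before it can act.

    reagent in the reaction phase ⇌ reagent in the second phase, rate k1*([reagent in the reaction phase] - [reagent in the second phase]/K1) per volume of the first phase (K1 = 16, k1 = 0.0097 s⁻¹)
    substrate + reagent in the reaction phase → target (k2 = 0.83 M⁻¹ s⁻¹)
    reagent in the reaction phase + target → over-reacted product (k3 = 0.16 M⁻¹ s⁻¹)
    target ⇌ isomer of the product (K4 = 17, k4 = 0.0084 s⁻¹)

substrate 0.050 M; reagent in the second phase 0.0500 M; time 2.0 min; volume of the second phase over the first 0.25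

- target at 2.0 min, in percent of the substrate charged
- part of the substrate charged that has reacted at 2.0 min

- in the second phase: reagent in the second phase; everything else is in the first
- charges count per volume of the first phase; a concentration in a rate is the amount of a species over the volume of its own phase; every rate counts per litre of the first phase
- run time (flask): 2.0 min

Begin with the reagent in the reaction phase. Hold the reagent in the second phase at its charge; partition equilibrium then offers a level of 25.0% of the substrate charge. Substrate as charged removes reagent with a coefficient of 0.0415 s⁻¹, larger than the transfer coefficient of 0.0097 s⁻¹, which makes transfer the rate-limiting step. So expect a resting level of 4.74% of the substrate charge, reached after a lag of 19.5 s.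

Now fold these into one number, 0.197, the turnover count: the number of substrate lifetimes under the resting reagent that fit into the run after the lag. Substrate then falls pseudo-first-order, so the exponential of this count gives 17.9% reacted.

Test whether this number is enough. It counts substrate reacted, not target, and target passes on to the isomer of the product. Count that too: 0.844 forward turnovers keep a share of 67.5% of what was made, so reckon on 12.1% target.

The forecast, lower on both counts, gives 10.8% target and 17.1% reacted, holding that “Transfer out of the second phase is the bottleneck”. The flask gives 11.0% target and 16.9% reacted.

Now take away the slowness of the uptake of reagent in the second phase: target in this flask at 2.0 min rises from 11.0% to 26.3%, which covers 17% of what is missing. Left until 3.0 min, the same flask counts 0.315 turnovers, hence 27.1% reacted; the run gives less, 25.2%, with target at 13.1%.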